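**Plan**
- Numbering as in the target: C1 (CH–CH3), C2, C3 (CH–OAc), C4 (CH–C11), C4a/C8a (ring fusion), C6 (C–CO2H), C7/C8 (C–OH), side chain C11(CH3)–C12–C13–C14=C15.
- Cuts: C6–CO2H (aryllithium + CO2); C13–C14 and C12=C13 (Suzuki, Wittig), so that C12 becomes a carbonyl bound to the C3 oxygen; C4–C4a (ring closure); C3–C4 (carbonyl allylation); C1–C8a (conjugate arylation).
- Forward: bought arene → C1–C8a → chain grown to an α-methylbutenolide (O–C3–C4=C11(CH3)–C12=O, a temporary ring) → carbocycle C1–C2–C3–C4–C4a–C8a closed last through C4–C4a → lactone unravelled into the side chain → CO2H, acetate, free catechol.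
- Enabling feature: C4a is the only free position ortho to the C8a chain and is para to the C7 oxygen; O–C3–C4–C11(CH3)–C12 is a γ-lactone in waiting, in which cis C3–O/C4–C11 is a cis ring fusion and the 11S methyl is the exo epimer.
- Stereochemistry: C1 from Rh/BINAP arylation, C3 from Cr/bis(oxazoline) allylation, C4 from the C3 tether in the ring closure, C11 from equilibration of the lactone.

Key step: step 5

Assumption: building blocks 1, 2, 5 and 16 are purchased, and the BINAP and bis(oxazoline) antipodes are those that give the configurations drawn.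

**Step 1**
Reactants: 1 2,3-dimethoxyphenylboronic acid; 2 ethyl (E)-but-2-enoate
Product: 3 ethyl (3R)-3-(2,3-dimethoxyphenyl)butanoate
Conditions: Rh(acac)(C2H4)2 (3 mol%), BINAP (antipode for 3R), dioxane/H2O, 100 °C
Reagents that add atoms: none
Why: Hayashi–Miyaura Rh-catalysed asymmetric 1,4-addition; the aryl–Rh species should add to the enoate face selected by BINAP, which sets C1 (R).

**Step 2**
Reactants: 3 ethyl (3R)-3-(2,3-dimethoxyphenyl)butanoate
Product: 4 (3R)-3-(2,3-dimethoxyphenyl)butanal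
Conditions: DIBAL-H (1.1 equiv), CH2Cl2, −78 °C; Rochelle salt
Reagents that add atoms: none
Why: DIBAL-H partial reduction of an ester; the aluminium hemiacetal is stable at −78 °C and should release the aldehyde on work-up, and C1 is not α to the carbonyl so it cannot epimerise.

**Step 3**
Reactants: 4 (3R)-3-(2,3-dimethoxyphenyl)butanal; 5 ethyl 2-(bromomethyl)acrylate
Product: 8 (5R)-5-[(2R)-2-(2,3-dimethoxyphenyl)propyl]-3-methylideneoxolan-2-one, via silyl ether 6 (not isolated), via hydroxy ester 7 (not isolated)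
Conditions: CrCl2 (10 mol%), chiral carbazole-bis(oxazoline) ligand (antipode for 5R), Mn, TMSCl, Et3N (cat.), THF, rt; then 1 M HCl; TsOH (cat.), CH2Cl2, rt
Reagents that add atoms: none
Why: Catalytic asymmetric Nozaki–Hiyama–Kishi 2-(alkoxycarbonyl)allylation followed by lactonisation; the ligated allylchromium(III) should add through a six-membered transition state to the aldehyde face chosen by the ligand (catalyst control, the 1,3-related C1 centre exerting little bias), which sets C3.

**Step 4**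
Reactants: 8 (5R)-5-[(2R)-2-(2,3-dimethoxyphenyl)propyl]-3-methylideneoxolan-2-one
Product: 9 (5R)-5-[(2R)-2-(2,3-dimethoxyphenyl)propyl]-3-methylfuran-2(5H)-one
Conditions: RhCl3·3H2O (5 mol%), EtOH, reflux
Reagents that add atoms: none
Why: Transition-metal-catalysed alkene isomerisation (Rh–H addition/β-hydride elimination) should move the exocyclic double bond into the ring to give the more stable trisubstituted butenolide without touching the C3–H bond.

**Step 5**
Reactants: 9 (5R)-5-[(2R)-2-(2,3-dimethoxyphenyl)propyl]-3-methylfuran-2(5H)-one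
Product: 11 (1R,3aR,5R,9bS)-6,7-dimethoxy-1,5-dimethyl-3a,4,5,9b-tetrahydronaphtho[2,1-b]furan-2(1H)-one, via 1-epi-lactone 10 (not isolated)
Conditions: TfOH (3 equiv), CH2Cl2, 0 °C → rt; then DBU (excess), toluene, 80 °C
Reagents that add atoms: none
Why: O-Protonation of the butenolide makes C4 the electrophilic β-carbon of a hydroxyfuranylium (allyl) cation, the arene attacks through C4a and loses the C4a proton, and the lactone enol then ketonises; this is an intramolecular Friedel–Crafts conjugate addition, the acid-promoted hydroarylation known for α,β-unsaturated esters and lactones. The carbocycle closes 6-exo-trig on the C4=C11 bond. C4 is set by C3, because the three-atom tether C3–C2–C1 can deliver the arene only to the butenolide face that carries the C3–C2 bond, which gives the cis-fused lactone and therefore C3–O and C4–C11 cis. C11 is set by thermodynamics: kinetic protonation of the enol from the open convex face should leave the methyl endo (10), and DBU should equilibrate it through the lactone enolate to the exo epimer 11 (methyl trans to the C4–C4a bond), which corresponds to 11S. Regioselectivity needs no choice, since C4a is the only free position ortho to the tether and is para to the C7 methoxy group (the C8 methoxy group is twisted out of conjugation); the selectivity at stake is conjugate addition against ionisation of the C3–O bond, which low temperature and the nucleophilic dimethoxyarene should favour.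

**Step 6**
Reactants: 11 (1R,3aR,5R,9bS)-6,7-dimethoxy-1,5-dimethyl-3a,4,5,9b-tetrahydronaphtho[2,1-b]furan-2(1H)-one
Product: 12 (1R,3aR,5R,9bS)-6,7-dihydroxy-1,5-dimethyl-3a,4,5,9b-tetrahydronaphtho[2,1-b]furan-2(1H)-one
Conditions: BBr3 (3 equiv), CH2Cl2, −78 → 0 °C; H2O
Reagents that add atoms: none
Why: BBr3 cleavage of aryl methyl ethers (Lewis acid–base adduct, bromide SN2 at methyl) should spare the lactone at low temperature; it is done here because methyl ethers could not be removed at the end beside the acetate and the alkene.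

**Step 7**
Reactants: 12 (1R,3aR,5R,9bS)-6,7-dihydroxy-1,5-dimethyl-3a,4,5,9b-tetrahydronaphtho[2,1-b]furan-2(1H)-one
Product: 13 (1R,3aR,5R,9bS)-6,7-bis(methoxymethoxy)-1,5-dimethyl-3a,4,5,9b-tetrahydronaphtho[2,1-b]furan-2(1H)-one
Conditions: MOMCl, i-Pr2NEt, n-Bu4NI (cat.), CH2Cl2, 0 → 40 °C
Reagents that add atoms: chloromethyl methyl ether (MOMCl), COCCl
Why: O-Alkylation of both phenols (Williamson-type acetal formation) should give MOM ethers, which later direct the ortho-lithiation and come off under mild non-hydrolytic conditions.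

**Step 8**
Reactants: 13 (1R,3aR,5R,9bS)-6,7-bis(methoxymethoxy)-1,5-dimethyl-3a,4,5,9b-tetrahydronaphtho[2,1-b]furan-2(1H)-one
Product: 14 (1R,3aR,5R,9bS)-6,7-bis(methoxymethoxy)-1,5-dimethyl-1,2,3a,4,5,9b-hexahydronaphtho[2,1-b]furan-2-ol (both anomers)
Conditions: DIBAL-H (1.1 equiv), CH2Cl2, −78 °C; Rochelle salt
Reagents that add atoms: none
Why: DIBAL-H reduction of a lactone should stop at the aluminium lactolate at −78 °C, and no stereocentre is touched.

**Step 9**
Reactants: 14 (1R,3aR,5R,9bS)-6,7-bis(methoxymethoxy)-1,5-dimethyl-1,2,3a,4,5,9b-hexahydronaphtho[2,1-b]furan-2-ol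
Product: 15 (1S,2R,4R)-1-[(2S)-but-3-en-2-yl]-5,6-bis(methoxymethoxy)-4-methyl-1,2,3,4-tetrahydronaphthalen-2-ol
Conditions: Ph3PCH3Br, KHMDS, THF, 0 °C → rt
Reagents that add atoms: methyltriphenylphosphonium bromide, C[P+](c1ccccc1)(c1ccccc1)c1ccccc1.[Br-]
Why: Wittig methylenation of the lactol through its open hydroxy-aldehyde form should turn C12 into the C12=C13 vinyl group and free the C3 hydroxyl, with excess ylide at low temperature outrunning enolisation at C11.

**Step 10**
Reactants: 15 (1S,2R,4R)-1-[(2S)-but-3-en-2-yl]-5,6-bis(methoxymethoxy)-4-methyl-1,2,3,4-tetrahydronaphthalen-2-ol; 16 1-bromo-2-methylprop-1-ene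
Product: 18 (1S,2R,4R)-5,6-bis(methoxymethoxy)-4-methyl-1-[(2S)-6-methylhept-5-en-2-yl]-1,2,3,4-tetrahydronaphthalen-2-ol, via B-alkyl-9-BBN adduct 17 (not isolated)
Conditions: 9-BBN (2.5 equiv), THF, rt; then 16, Pd(dppf)Cl2 (5 mol%), AsPh3, aq. K3PO4, DMF, rt → 50 °C
Reagents that add atoms: none
Why: Anti-Markovnikov hydroboration with 9-BBN should place boron on C13, and B-alkyl Suzuki–Miyaura coupling with the vinyl bromide then forms C13–C14 with the trisubstituted alkene already in place; the C3 hydroxyl travels as its borinate and is released in the basic aqueous phase.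

**Step 11**
Reactants: 18 (1S,2R,4R)-5,6-bis(methoxymethoxy)-4-methyl-1-[(2S)-6-methylhept-5-en-2-yl]-1,2,3,4-tetrahydronaphthalen-2-ol
Product: 20 (5R,7R,8S)-7-hydroxy-3,4-bis(methoxymethoxy)-5-methyl-8-[(2S)-6-methylhept-5-en-2-yl]-5,6,7,8-tetrahydronaphthalene-2-carboxylic acid, via dilithio species 19 (not isolated)
Conditions: n-BuLi (3.5 equiv), TMEDA, THF, −78 → 0 °C; CO2, −78 °C; 1 M HCl to pH 3 at 0 °C
Reagents that add atoms: carbon dioxide, O=C=O
Why: Directed ortho-metalation; the C7 OMOM group should direct lithiation to C6, its only free ortho position (the C8 OMOM group has none), and CO2 traps the aryllithium, while the C3 alkoxide only consumes one equivalent of base.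

**Step 12**
Reactants: 20 (5R,7R,8S)-7-hydroxy-3,4-bis(methoxymethoxy)-5-methyl-8-[(2S)-6-methylhept-5-en-2-yl]-5,6,7,8-tetrahydronaphthalene-2-carboxylic acid
Product: 21 (5R,7R,8S)-7-acetoxy-3,4-bis(methoxymethoxy)-5-methyl-8-[(2S)-6-methylhept-5-en-2-yl]-5,6,7,8-tetrahydronaphthalene-2-carboxylic acid
Conditions: Ac2O, pyridine, DMAP (cat.), CH2Cl2, rt; aqueous work-up
Reagents that add atoms: acetic anhydride, CC(=O)OC(C)=O
Why: DMAP-catalysed acylation should acetylate only the C3 hydroxyl, because both phenols are still masked and the mixed anhydride formed at the carboxylic acid is hydrolysed on aqueous work-up.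

**Step 13**
Reactants: 21 (5R,7R,8S)-7-acetoxy-3,4-bis(methoxymethoxy)-5-methyl-8-[(2S)-6-methylhept-5-en-2-yl]-5,6,7,8-tetrahydronaphthalene-2-carboxylic acid
Product: 22 (5R,7R,8S)-7-acetoxy-3,4-dihydroxy-5-methyl-8-[(2S)-6-methylhept-5-en-2-yl]-5,6,7,8-tetrahydronaphthalene-2-carboxylic acid (CNP0201371.1)
Conditions: TMSOTf, 2,2′-bipyridyl, CH2Cl2, 0 °C → rt; then H2O
Reagents that add atoms: none
Why: Mild non-protic acetal cleavage; TMSOTf/2,2′-bipyridyl should convert the aryl MOM ethers into silyl ethers through a bipyridinium intermediate, and water then hydrolyses them, conditions under which the secondary acetate, the carboxylic acid and the trisubstituted alkene should survive.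

**Compound list**
1 | 2,3-dimethoxyphenylboronic acid | COc1cccc(B(O)O)c1OC | starting material
2 | ethyl (E)-but-2-enoate | C/C=C/C(=O)OCC | starting material
3 | ethyl (3R)-3-(2,3-dimethoxyphenyl)butanoate | CCOC(=O)C[C@@H](C)c1cccc(OC)c1OC | intermediate
4 | (3R)-3-(2,3-dimethoxyphenyl)butanal | O=CC[C@@H](C)c1cccc(OC)c1OC | intermediate
5 | ethyl 2-(bromomethyl)acrylate | C=C(CBr)C(=O)OCC | starting material
6 | ethyl (4R,6R)-6-(2,3-dimethoxyphenyl)-2-methylidene-4-(trimethylsilyloxy)heptanoate (not isolated) | CCOC(=O)C(=C)C[C@H](O[Si](C)(C)C)C[C@@H](C)c1cccc(OC)c1OC | intermediate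
7 | ethyl (4R,6R)-6-(2,3-dimethoxyphenyl)-4-hydroxy-2-methylideneheptanoate (not isolated) | CCOC(=O)C(=C)C[C@H](O)C[C@@H](C)c1cccc(OC)c1OC | intermediate
8 | (5R)-5-[(2R)-2-(2,3-dimethoxyphenyl)propyl]-3-methylideneoxolan-2-one | C=C1C[C@@H](C[C@@H](C)c2cccc(OC)c2OC)OC1=O | intermediate
9 | (5R)-5-[(2R)-2-(2,3-dimethoxyphenyl)propyl]-3-methylfuran-2(5H)-one | CC1=C[C@@H](C[C@@H](C)c2cccc(OC)c2OC)OC1=O | intermediate
10 | (1S,3aR,5R,9bS)-6,7-dimethoxy-1,5-dimethyl-3a,4,5,9b-tetrahydronaphtho[2,1-b]furan-2(1H)-one (C11 epimer, not isolated) | O=C1O[C@@H]2C[C@@H](C)c3c(ccc(OC)c3OC)[C@@H]2[C@@H]1C | intermediate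
11 | (1R,3aR,5R,9bS)-6,7-dimethoxy-1,5-dimethyl-3a,4,5,9b-tetrahydronaphtho[2,1-b]furan-2(1H)-one | O=C1O[C@@H]2C[C@@H](C)c3c(ccc(OC)c3OC)[C@@H]2[C@H]1C | intermediate
12 | (1R,3aR,5R,9bS)-6,7-dihydroxy-1,5-dimethyl-3a,4,5,9b-tetrahydronaphtho[2,1-b]furan-2(1H)-one | O=C1O[C@@H]2C[C@@H](C)c3c(ccc(O)c3O)[C@@H]2[C@H]1C | intermediate
13 | (1R,3aR,5R,9bS)-6,7-bis(methoxymethoxy)-1,5-dimethyl-3a,4,5,9b-tetrahydronaphtho[2,1-b]furan-2(1H)-one | O=C1O[C@@H]2C[C@@H](C)c3c(ccc(OCOC)c3OCOC)[C@@H]2[C@H]1C | intermediate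
14 | (1R,3aR,5R,9bS)-6,7-bis(methoxymethoxy)-1,5-dimethyl-1,2,3a,4,5,9b-hexahydronaphtho[2,1-b]furan-2-ol (both anomers) | OC1O[C@@H]2C[C@@H](C)c3c(ccc(OCOC)c3OCOC)[C@@H]2[C@H]1C | intermediate
15 | (1S,2R,4R)-1-[(2S)-but-3-en-2-yl]-5,6-bis(methoxymethoxy)-4-methyl-1,2,3,4-tetrahydronaphthalen-2-ol | O[C@@H]1C[C@@H](C)c2c(ccc(OCOC)c2OCOC)[C@@H]1[C@@H](C)C=C | intermediate
16 | 1-bromo-2-methylprop-1-ene | CC(C)=CBr | starting material
17 | O,C13-bis(9-borabicyclo[3.3.1]nonan-9-yl) adduct of 15 (not isolated) | B1(C2CCCC1CCC2)O[C@@H]1C[C@@H](C)c2c(ccc(OCOC)c2OCOC)[C@@H]1[C@@H](C)CCB1C2CCCC1CCC2 | intermediate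
18 | (1S,2R,4R)-5,6-bis(methoxymethoxy)-4-methyl-1-[(2S)-6-methylhept-5-en-2-yl]-1,2,3,4-tetrahydronaphthalen-2-ol | O[C@@H]1C[C@@H](C)c2c(ccc(OCOC)c2OCOC)[C@@H]1[C@@H](C)CCC=C(C)C | intermediate
19 | lithium alkoxide of 18 lithiated at C6 (not isolated) | [Li]O[C@@H]1C[C@@H](C)c2c(cc([Li])c(OCOC)c2OCOC)[C@@H]1[C@@H](C)CCC=C(C)C | intermediate
20 | (5R,7R,8S)-7-hydroxy-3,4-bis(methoxymethoxy)-5-methyl-8-[(2S)-6-methylhept-5-en-2-yl]-5,6,7,8-tetrahydronaphthalene-2-carboxylic acid | O[C@@H]1C[C@@H](C)c2c(cc(C(=O)O)c(OCOC)c2OCOC)[C@@H]1[C@@H](C)CCC=C(C)C | intermediate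
21 | (5R,7R,8S)-7-acetoxy-3,4-bis(methoxymethoxy)-5-methyl-8-[(2S)-6-methylhept-5-en-2-yl]-5,6,7,8-tetrahydronaphthalene-2-carboxylic acid | CC(=O)O[C@@H]1C[C@@H](C)c2c(cc(C(=O)O)c(OCOC)c2OCOC)[C@@H]1[C@@H](C)CCC=C(C)C | intermediate
22 | (5R,7R,8S)-7-acetoxy-3,4-dihydroxy-5-methyl-8-[(2S)-6-methylhept-5-en-2-yl]-5,6,7,8-tetrahydronaphthalene-2-carboxylic acid (CNP0201371.1) | CC(=O)O[C@@H]1C[C@@H](C)c2c(cc(C(=O)O)c(O)c2O)[C@@H]1[C@@H](C)CCC=C(C)C | target

**Totals**
Total step count: 13. Longest linear sequence: 13 steps (1 → 22); all other inputs are bought.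

**Steps most likely to fail**

Step 5. The α-methylbutenolide may be activated too weakly, or acid may ionise the C3–O bond (loss of the C3 configuration, elimination to a dienoic acid) faster than conjugate addition; equilibration at C11 may also stay incomplete. The fallback sets out from 9 and closes the same bond by a radical instead of a cation. Bromination para to the C7 methoxy group (NBS, MeCN, 0 °C) should give (5R)-5-[(2R)-2-(6-bromo-2,3-dimethoxyphenyl)propyl]-3-methylfuran-2(5H)-one F1. Bu3SnH/AIBN (benzene, 80 °C, slow addition) should then add the aryl radical 6-exo-trig to C4 of the butenolide, cis-fused for the same geometric reason, and DBU equilibration of C11 brings the route back at 11.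

Step 3. Catalyst control at C3 may be poor beside the remote C1 centre, giving diastereomeric lactones, or the allyl bromide may be consumed by reductive self-coupling. The fallback sets out from 4 and builds the butenolide by metathesis. Vinylmagnesium bromide should give (5R)-5-(2,3-dimethoxyphenyl)hex-1-en-3-ol as C3 epimers F2, and Dess–Martin oxidation the enone (5R)-5-(2,3-dimethoxyphenyl)hex-1-en-3-one F3. Corey–Bakshi–Shibata reduction (antipode for 3R) should give (3R,5R)-5-(2,3-dimethoxyphenyl)hex-1-en-3-ol F4. Methacryloyl chloride/Et3N/DMAP should give (3R,5R)-5-(2,3-dimethoxyphenyl)hex-1-en-3-yl 2-methylprop-2-enoate F5, and ring-closing metathesis (Grubbs second-generation catalyst, toluene, 80 °C) returns the route at 9.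

Step 9. The basic ylide may enolise the open-chain hydroxy aldehyde and epimerise C11 before olefination, or the lactol may open sluggishly. The fallback sets out from 14 and extends the chain with a non-basic stabilised ylide. Ph3P=CHCO2Et (toluene, 80 °C) should give ethyl (2E,4S)-4-[(1S,2R,4R)-2-hydroxy-5,6-bis(methoxymethoxy)-4-methyl-1,2,3,4-tetrahydronaphthalen-1-yl]pent-2-enoate F6. Immediate hydrogenation (H2, Pd/C, EtOAc; no other alkene is present yet) should give ethyl (4S)-4-[(1S,2R,4R)-2-hydroxy-5,6-bis(methoxymethoxy)-4-methyl-1,2,3,4-tetrahydronaphthalen-1-yl]pentanoate F7. DIBAL-H at −78 °C should give (4S)-4-[(1S,2R,4R)-2-hydroxy-5,6-bis(methoxymethoxy)-4-methyl-1,2,3,4-tetrahydronaphthalen-1-yl]pentanal F8, whose α-carbon is a plain CH2. Wittig reaction with isopropylidenetriphenylphosphorane returns the route at 18.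

**Further compounds**
F1 | step 5 | (5R)-5-[(2R)-2-(6-bromo-2,3-dimethoxyphenyl)propyl]-3-methylfuran-2(5H)-one | CC1=C[C@@H](C[C@@H](C)c2c(Br)ccc(OC)c2OC)OC1=O
F2 | step 3 | (5R)-5-(2,3-dimethoxyphenyl)hex-1-en-3-ol (C3 epimers) | C=CC(O)C[C@@H](C)c1cccc(OC)c1OC
F3 | step 3 | (5R)-5-(2,3-dimethoxyphenyl)hex-1-en-3-one | C=CC(=O)C[C@@H](C)c1cccc(OC)c1OC
F4 | step 3 | (3R,5R)-5-(2,3-dimethoxyphenyl)hex-1-en-3-ol | C=C[C@H](O)C[C@@H](C)c1cccc(OC)c1OC
F5 | step 3 | (3R,5R)-5-(2,3-dimethoxyphenyl)hex-1-en-3-yl 2-methylprop-2-enoate | C=C(C)C(=O)O[C@@H](C=C)C[C@@H](C)c1cccc(OC)c1OC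
F6 | step 9 | ethyl (2E,4S)-4-[(1S,2R,4R)-2-hydroxy-5,6-bis(methoxymethoxy)-4-methyl-1,2,3,4-tetrahydronaphthalen-1-yl]pent-2-enoate | O[C@@H]1C[C@@H](C)c2c(ccc(OCOC)c2OCOC)[C@@H]1[C@@H](C)/C=C/C(=O)OCC
F7 | step 9 | ethyl (4S)-4-[(1S,2R,4R)-2-hydroxy-5,6-bis(methoxymethoxy)-4-methyl-1,2,3,4-tetrahydronaphthalen-1-yl]pentanoate | O[C@@H]1C[C@@H](C)c2c(ccc(OCOC)c2OCOC)[C@@H]1[C@@H](C)CCC(=O)OCC
F8 | step 9 | (4S)-4-[(1S,2R,4R)-2-hydroxy-5,6-bis(methoxymethoxy)-4-methyl-1,2,3,4-tetrahydronaphthalen-1-yl]pentanal | O[C@@H]1C[C@@H](C)c2c(ccc(OCOC)c2OCOC)[C@@H]1[C@@H](C)CCC=O
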